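Ring C (the pyran ring) of the galloylated epigallocatechin unit is cut across O1–C2 and C3–C4. O1, C8a, C4a and C4 are read as an ortho-quinone methide whose C4 already carries C8 of the terminal epicatechin unit. C2=C3 is read as a (Z)-enol gallate of the pyrogallol-type arylacetaldehyde. One chiral-acid-catalysed oxa-[4+2] cycloaddition should close ring C, set C2, C3 and C4, install ring B and the 3-O-galloyl ester, and funnel both carbinol epimers of its benzhydrol precursor into one configuration. Two C4→C8 couplings with an epigallocatechin electrophile and a global hydrogenolysis complete the tetramer.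

Key step: step 8

Remark: from the upper end the four flavan units are called the top unit, the middle unit, the gallate unit and the bottom unit (the epicatechin). Each has ring A (phloroglucinol ring), ring B (pendant aryl) and ring C (pyran), in the usual flavan numbering.

Assumption: the (R) enantiomer of the phosphoric acid TRIP is written as the one that exposes the required face of the ortho-quinone methide. This sense of induction is assigned by analogy with related cycloadditions; if it proved opposite, the (S) acid would be used in the same step.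

Step 1
Reactants: 1 (−)-epicatechin
Product: 2 5,7,3',4'-tetra-O-benzyl-(−)-epicatechin
Conditions: BnBr (4.2 equiv), K2CO3, DMF, 0 °C to rt, argon
Reagents that add atoms: benzyl bromide, BrCc1ccccc1
Why: Williamson etherification in which K2CO3 deprotonates only the four phenols, so the secondary 3-OH and the C2/C3 stereocentres should stay untouched.

Step 2
Reactants: 2 5,7,3',4'-tetra-O-benzyl-(−)-epicatechin
Product: 3 3,5,7,3',4'-penta-O-benzyl-(−)-epicatechin
Conditions: NaH, BnBr, Bu4NI (cat.), DMF, 0 °C to rt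
Reagents that add atoms: benzyl bromide, BrCc1ccccc1
Why: Williamson etherification of the secondary alkoxide, which cannot epimerise C2 because no free phenol is left to open ring C through a quinone methide.

Step 3
Reactants: 3 3,5,7,3',4'-penta-O-benzyl-(−)-epicatechin
Product: 4 8-bromo-3,5,7,3',4'-penta-O-benzyl-(−)-epicatechin
Conditions: NBS (1.0 equiv), CH2Cl2, −78 °C to rt
Reagents that add atoms: N-bromosuccinimide, O=C1CCC(=O)N1Br
Why: electrophilic aromatic bromination, which in 5,7-dibenzyloxyflavans should take place at C8, the most nucleophilic and accessible position of ring A.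

Step 4
Reactants: 5 2,4,6-trihydroxybenzaldehyde
Product: 6 2,4-bis(benzyloxy)-6-hydroxybenzaldehyde
Conditions: BnBr (2.05 equiv), K2CO3, DMF, rt
Reagents that add atoms: benzyl bromide, BrCc1ccccc1
Why: Williamson etherification that should stop at the dibenzyl ether because the last phenol is locked in a hydrogen bond to the formyl group and is the least nucleophilic.

Step 5
Reactants: 4 8-bromo-3,5,7,3',4'-penta-O-benzyl-(−)-epicatechin; 6 2,4-bis(benzyloxy)-6-hydroxybenzaldehyde
Product: 9 (2-hydroxy-4,6-dibenzyloxyphenyl)(penta-O-benzylepicatechin-8-yl)methanol as a mixture of carbinol epimers, via sodium phenoxide 7 (not isolated), via aryllithium 8 (not isolated)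
Conditions: 4, n-BuLi, THF, −78 °C; then 7 (from 6, NaH, THF, 0 °C), −78 to 0 °C; H2O; chromatography on Et3N-deactivated silica
Reagents that add atoms: none
Why: bromine–lithium exchange followed by 1,2-addition of the aryllithium to the aldehyde, with the phenol pre-deprotonated so that it cannot quench 8; the new carbinol centre forms unselectively and is erased in step 8.

Step 6
Reactants: 10 3,4,5-tris(benzyloxy)benzaldehyde
Product: 11 1,2,3-tris(benzyloxy)-5-ethynylbenzene
Conditions: Ohira–Bestmann reagent, K2CO3, MeOH/THF, rt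
Reagents that add atoms: dimethyl (1-diazo-2-oxopropyl)phosphonate, CC(=O)C(=[N+]=[N-])P(=O)(OC)OC
Why: Seyferth–Gilbert homologation in the Ohira–Bestmann variant, in which the diazomethylphosphonate anion formed in the flask adds to the aldehyde and the alkylidene carbene rearranges to the terminal alkyne.

Step 7
Reactants: 11 1,2,3-tris(benzyloxy)-5-ethynylbenzene; 12 3,4,5-tris(benzyloxy)benzoic acid
Product: 13 (Z)-2-[3,4,5-tris(benzyloxy)phenyl]ethenyl 3,4,5-tris(benzyloxy)benzoate
Conditions: Ru(η3-CH2C(CH3)CH2)2(Ph2P(CH2)4PPh2) (3 mol %), toluene, 60 °C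
Reagents that add atoms: none
Why: ruthenium-catalysed anti-Markovnikov hydro-oxycarbonylation of a terminal alkyne, in which the carboxylate attacks the α-carbon of a ruthenium vinylidene and protonolysis should deliver the Z-enol ester under kinetic control.

Step 8
Reactants: 9 (2-hydroxy-4,6-dibenzyloxyphenyl)(penta-O-benzylepicatechin-8-yl)methanol (both epimers); 13 (Z)-2-[3,4,5-tris(benzyloxy)phenyl]ethenyl 3,4,5-tris(benzyloxy)benzoate
Product: 15 perbenzylated epigallocatechin 3-O-gallate-(4β→8)-epicatechin, via ortho-quinone methide 14 (not isolated)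
Conditions: (R)-TRIP [(R)-3,3'-bis(2,4,6-triisopropylphenyl)-1,1'-binaphthyl-2,2'-diyl hydrogen phosphate] (10 mol %), 13 (2.5 equiv), 5 Å MS, toluene, −20 °C to rt, 9 added slowly
Reagents that add atoms: none
Why: Proposed new method: the chiral phosphoric acid dehydrates either carbinol epimer of 9 to the planar, phosphate-bound ortho-quinone methide 14, whose O1=C8a–C4a=C4 heterodiene adds across C2=C3 of 13 in an asynchronous inverse-electron-demand oxa-Diels–Alder reaction in which C4–C3 bonding runs ahead, positive charge builds at benzylic C2 and O1 then closes onto C2. The closest known reaction type is the Brønsted-acid-catalysed (also chiral-phosphoric-acid-catalysed) [4+2] cycloaddition of ortho-quinone methides from ortho-hydroxybenzhydrols with electron-rich β-substituted styrenes to 2,4-diarylchromans, and what is new is an enol ester (a β-acyloxystyrene) as the 2π partner. Ring C of the gallate unit is closed as a six-membered ring by intermolecular [4π+2π] cycloaddition, which in its stepwise limit ends with phenolic O1 capturing the C2 benzylic cation. C2 and C3 should come out cis because the Z geometry of 13 is transferred suprafacially, C4 should come out trans to the 3-O-galloyl group because the E-configured methide with its twisted, bulky epicatechinyl group at C4 admits the alkene only in the exo orientation (the Z rotamer reacting endo would give the same isomer), and the absolute sense (2R,3R with the 4β-aryl bond) is set by the chiral phosphate pocket, which shields one face of 14, while the carbinol centre of 9 is erased. The step needs C4 to bond to the acyloxy-bearing carbon, which is secured because the oxygen lone pair of 13 is tied up in the ester, so that the para-benzyloxybenzyl cation at C2, further assisted by the galloyl carbonyl, outweighs the poorly stabilised α-acyloxy cation of the reverse orientation. Self-alkylation of the electron-rich arene rings by 14 is held back by the crowding at C4, by the excess of 13 and by slow addition of 9.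

Step 9
Reactants: 16 (−)-epigallocatechin
Product: 17 5,7,3',4',5'-penta-O-benzyl-(−)-epigallocatechin
Conditions: BnBr (5.5 equiv), K2CO3, DMF (degassed), 0 °C to rt, argon
Reagents that add atoms: benzyl bromide, BrCc1ccccc1
Why: Williamson etherification of the five phenols under a base too weak to touch the secondary 3-OH, with air excluded to protect the pyrogallol ring; no stereocentre is affected.

Step 10
Reactants: 17 5,7,3',4',5'-penta-O-benzyl-(−)-epigallocatechin
Product: 18 4β-(2-ethoxyethoxy)-5,7,3',4',5'-penta-O-benzyl-(−)-epigallocatechin (4-alkoxy group trans to the 3-OH)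
Conditions: DDQ (2 equiv), 2-ethoxyethanol, CH2Cl2, rt
Reagents that add atoms: 2-ethoxyethanol, CCOCCO
Why: DDQ benzylic oxidation by hydride abstraction at C4, which two benzyloxy groups of ring A activate, followed by capture of the cation by the alcohol from the face anti to the 3-OH, which sets C4 as the 4β-ether under substrate control.

Step 11
Reactants: 15 perbenzylated epigallocatechin 3-O-gallate-(4β→8)-epicatechin; 18 4β-(2-ethoxyethoxy)-5,7,3',4',5'-penta-O-benzyl-(−)-epigallocatechin
Product: 19 protected trimer penta-O-benzylepigallocatechin-(4β→8)-[perbenzylated epigallocatechin 3-O-gallate]-(4β→8)-penta-O-benzylepicatechin (3-OH of the middle unit free)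
Conditions: TMSOTf (0.2 equiv), CH2Cl2, −78 to −40 °C, 18 (1.2 equiv) added slowly; then Et3N, aq. NaHCO3
Reagents that add atoms: none
Why: Lewis-acid-promoted Friedel–Crafts-type flavan coupling in which ionisation of the C4 ether of 18 gives a benzylic cation that C8 of ring A of the gallate unit, the most nucleophilic free position of 15, should attack anti to the 3-OH to set the 4β (3,4-trans) bond.

Step 12
Reactants: 19 protected trimer; 18 4β-(2-ethoxyethoxy)-5,7,3',4',5'-penta-O-benzyl-(−)-epigallocatechin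
Product: 20 protected tetramer (the target skeleton carrying twenty-three benzyl groups; the 3-OH of the top unit free; the 3-OH of the middle unit free)
Conditions: TMSOTf (0.2 equiv), CH2Cl2, −78 to −40 °C, 18 (1.2 equiv) added slowly; then Et3N, aq. NaHCO3
Reagents that add atoms: none
Why: the same Lewis-acid-promoted Friedel–Crafts-type flavan coupling, now at C8 of ring A of the middle unit, the most nucleophilic and accessible free position of 19, again anti to the 3-OH of the incoming cation to set the 4β bond.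

Step 13
Reactants: 20 protected tetramer
Product: 21 target
Conditions: H2 (1 atm), Pd(OH)2/C, THF/MeOH/H2O, rt; filtration, lyophilisation
Reagents that add atoms: none
Why: catalytic hydrogenolysis of the 22 aryl benzyl ethers and the one alkyl benzyl ether under neutral conditions, which should leave the galloyl ester, the interflavan bonds and all stereocentres untouched.

Compound list
1 | (−)-epicatechin, (2R,3R) | Oc1cc(O)c2c(c1)O[C@H](c1ccc(O)c(O)c1)[C@H](O)C2 | starting material
2 | 5,7,3',4'-tetra-O-benzyl-(−)-epicatechin | c1c(OCc2ccccc2)cc(OCc2ccccc2)c2c1O[C@H](c1ccc(OCc3ccccc3)c(OCc3ccccc3)c1)[C@H](O)C2 | intermediate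
3 | 3,5,7,3',4'-penta-O-benzyl-(−)-epicatechin | c1c(OCc2ccccc2)cc(OCc2ccccc2)c2c1O[C@H](c1ccc(OCc3ccccc3)c(OCc3ccccc3)c1)[C@H](OCc1ccccc1)C2 | intermediate
4 | 8-bromo-3,5,7,3',4'-penta-O-benzyl-(−)-epicatechin | Brc1c(OCc2ccccc2)cc(OCc2ccccc2)c2c1O[C@H](c1ccc(OCc3ccccc3)c(OCc3ccccc3)c1)[C@H](OCc1ccccc1)C2 | intermediate
5 | 2,4,6-trihydroxybenzaldehyde | O=Cc1c(O)cc(O)cc1O | starting material
6 | 2,4-bis(benzyloxy)-6-hydroxybenzaldehyde | O=Cc1c(O)cc(OCc2ccccc2)cc1OCc1ccccc1 | intermediate
7 | sodium 3,5-bis(benzyloxy)-2-formylphenoxide | [Na+].[O-]c1cc(OCc2ccccc2)cc(OCc2ccccc2)c1C=O | intermediate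
8 | 8-lithio-3,5,7,3',4'-penta-O-benzyl-(−)-epicatechin | [Li]c1c(OCc2ccccc2)cc(OCc2ccccc2)c2c1O[C@H](c1ccc(OCc3ccccc3)c(OCc3ccccc3)c1)[C@H](OCc1ccccc1)C2 | intermediate
9 | (2-hydroxy-4,6-dibenzyloxyphenyl)(penta-O-benzylepicatechin-8-yl)methanol, both carbinol epimers | OC(c1c(O)cc(OCc2ccccc2)cc1OCc1ccccc1)c1c(OCc2ccccc2)cc(OCc2ccccc2)c2c1O[C@H](c1ccc(OCc3ccccc3)c(OCc3ccccc3)c1)[C@H](OCc1ccccc1)C2 | intermediate
10 | 3,4,5-tris(benzyloxy)benzaldehyde | O=Cc1cc(OCc2ccccc2)c(OCc2ccccc2)c(OCc2ccccc2)c1 | starting material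
11 | 1,2,3-tris(benzyloxy)-5-ethynylbenzene | C#Cc1cc(OCc2ccccc2)c(OCc2ccccc2)c(OCc2ccccc2)c1 | intermediate
12 | 3,4,5-tris(benzyloxy)benzoic acid | OC(=O)c1cc(OCc2ccccc2)c(OCc2ccccc2)c(OCc2ccccc2)c1 | starting material
13 | (Z)-2-[3,4,5-tris(benzyloxy)phenyl]ethenyl 3,4,5-tris(benzyloxy)benzoate | O=C(O/C=C\c1cc(OCc2ccccc2)c(OCc2ccccc2)c(OCc2ccccc2)c1)c1cc(OCc2ccccc2)c(OCc2ccccc2)c(OCc2ccccc2)c1 | intermediate
14 | ortho-quinone methide: (E)-3,5-bis(benzyloxy)-6-[(penta-O-benzylepicatechin-8-yl)methylidene]cyclohexa-2,4-dien-1-one | O=C1C=C(OCc2ccccc2)C=C(OCc2ccccc2)/C1=C\c1c(OCc2ccccc2)cc(OCc2ccccc2)c2c1O[C@H](c1ccc(OCc3ccccc3)c(OCc3ccccc3)c1)[C@H](OCc1ccccc1)C2 | intermediate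
15 | perbenzylated epigallocatechin 3-O-gallate-(4β→8)-epicatechin: gallate unit with 2,3-cis and 3,4-trans ring C, 5,7,3',4',5'-penta-O-benzyl and a tri-O-benzylgalloyl ester; bottom unit penta-O-benzyl | O=C(O[C@@H]1[C@@H](c2c(OCc3ccccc3)cc(OCc3ccccc3)c3c2O[C@H](c2ccc(OCc4ccccc4)c(OCc4ccccc4)c2)[C@H](OCc2ccccc2)C3)c2c(OCc3ccccc3)cc(OCc3ccccc3)cc2O[C@@H]1c1cc(OCc2ccccc2)c(OCc2ccccc2)c(OCc2ccccc2)c1)c1cc(OCc2ccccc2)c(OCc2ccccc2)c(OCc2ccccc2)c1 | intermediate
16 | (−)-epigallocatechin, (2R,3R) | Oc1cc(O)c2c(c1)O[C@H](c1cc(O)c(O)c(O)c1)[C@H](O)C2 | starting material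
17 | 5,7,3',4',5'-penta-O-benzyl-(−)-epigallocatechin | c1c(OCc2ccccc2)cc(OCc2ccccc2)c2c1O[C@H](c1cc(OCc3ccccc3)c(OCc3ccccc3)c(OCc3ccccc3)c1)[C@H](O)C2 | intermediate
18 | 4β-(2-ethoxyethoxy)-5,7,3',4',5'-penta-O-benzyl-(−)-epigallocatechin (2,3-cis, 3,4-trans) | CCOCCO[C@H]1c2c(OCc3ccccc3)cc(OCc3ccccc3)cc2O[C@H](c2cc(OCc3ccccc3)c(OCc3ccccc3)c(OCc3ccccc3)c2)[C@@H]1O | intermediate
19 | protected trimer (middle unit, gallate unit, bottom unit): eighteen benzyl groups; 3-OH of the middle unit free; both interflavan bonds 4β→8 | O=C(O[C@@H]1[C@@H](c2c(OCc3ccccc3)cc(OCc3ccccc3)c3c2O[C@H](c2ccc(OCc4ccccc4)c(OCc4ccccc4)c2)[C@H](OCc2ccccc2)C3)c2c(OCc3ccccc3)cc(OCc3ccccc3)c([C@H]3c4c(OCc5ccccc5)cc(OCc5ccccc5)cc4O[C@H](c4cc(OCc5ccccc5)c(OCc5ccccc5)c(OCc5ccccc5)c4)[C@@H]3O)c2O[C@@H]1c1cc(OCc2ccccc2)c(OCc2ccccc2)c(OCc2ccccc2)c1)c1cc(OCc2ccccc2)c(OCc2ccccc2)c(OCc2ccccc2)c1 | intermediate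
20 | protected tetramer: twenty-three benzyl groups; 3-OH of the top unit free; 3-OH of the middle unit free; all interflavan bonds 4β→8 | O=C(O[C@@H]1[C@@H](c2c(OCc3ccccc3)cc(OCc3ccccc3)c3c2O[C@H](c2ccc(OCc4ccccc4)c(OCc4ccccc4)c2)[C@H](OCc2ccccc2)C3)c2c(OCc3ccccc3)cc(OCc3ccccc3)c([C@H]3c4c(OCc5ccccc5)cc(OCc5ccccc5)c([C@H]5c6c(OCc7ccccc7)cc(OCc7ccccc7)cc6O[C@H](c6cc(OCc7ccccc7)c(OCc7ccccc7)c(OCc7ccccc7)c6)[C@@H]5O)c4O[C@H](c4cc(OCc5ccccc5)c(OCc5ccccc5)c(OCc5ccccc5)c4)[C@@H]3O)c2O[C@@H]1c1cc(OCc2ccccc2)c(OCc2ccccc2)c(OCc2ccccc2)c1)c1cc(OCc2ccccc2)c(OCc2ccccc2)c(OCc2ccccc2)c1 | intermediate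
21 | target | O=C(O[C@@H]1[C@@H](c2c(O)cc(O)c3c2O[C@H](c2ccc(O)c(O)c2)[C@H](O)C3)c2c(O)cc(O)c([C@H]3c4c(O)cc(O)c([C@H]5c6c(O)cc(O)cc6O[C@H](c6cc(O)c(O)c(O)c6)[C@@H]5O)c4O[C@H](c4cc(O)c(O)c(O)c4)[C@@H]3O)c2O[C@@H]1c1cc(O)c(O)c(O)c1)c1cc(O)c(O)c(O)c1 | target

Total step count: 13 steps.
Longest linear sequence: 8 steps (steps 1, 2, 3, 5, 8, 11, 12 and 13).

Steps most likely to fail

Step 8 (Proposed new method). What may go wrong: addition in the reverse orientation, with O1 bonding to the acyloxy-bearing carbon; endo approach or attack on the wrong face, giving ring C diastereomers; loss of the Z geometry through a long-lived open cation; or Friedel–Crafts self-alkylation of the electron-rich rings by the quinone methide. The fallback uses known chemistry and makes the bond between C4 of the gallate unit and C8 of the bottom unit last, from units of natural configuration. It sets out from 18: Steglich esterification with 12 (DCC, DMAP, CH2Cl2) should give the galloylated C4 electrophile 4β-(2-ethoxyethoxy)-penta-O-benzylepigallocatechin 3-O-[3,4,5-tris(benzyloxy)benzoate] F1. TMSOTf-promoted coupling of F1 with the nucleophile 3 (CH2Cl2, −78 °C) at C8, anti to the participating 3-O-acyl group, should then give 15, where the route is rejoined.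

Step 12. What may go wrong: self-condensation of the uncapped electrophile through its own C8, attack at C6 instead of C8 of the large nucleophile, or acid-induced scission and scrambling of the interflavan bonds already present. The fallback caps C8 of the incoming top unit with bromine. It sets out from 17: NBS bromination should give 8-bromo-5,7,3',4',5'-penta-O-benzylepigallocatechin F2, and DDQ with 2-ethoxyethanol should give its 4β-(2-ethoxyethoxy) derivative F3, which can no longer act as a nucleophile. TMSOTf coupling of F3 with 19 should give the 8-bromo protected tetramer F4. Hydrogenolysis of F4 (H2, Pd(OH)2/C, Et3N, THF/MeOH/H2O) removes the bromine together with all benzyl groups and comes back to the route at 21.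

Step 5. What may go wrong: sluggish addition of the hindered aryllithium to the deactivated, doubly ortho-substituted phenoxide aldehyde; proton transfer that quenches the aryllithium; or premature ionisation of the very electron-rich benzhydrol during isolation. The fallback reverses the polarity of the two partners. It sets out from 4: the aryllithium 8 is quenched with DMF to give 8-formyl-3,5,7,3',4'-penta-O-benzylepicatechin F5. Commercial 3,5-bis(benzyloxy)phenol is converted with EtMgBr into bromomagnesium 3,5-bis(benzyloxy)phenoxide F6. In toluene/CH2Cl2, F6 should add to F5 through a six-membered magnesium chelate (magnesium-phenoxide-directed ortho-hydroxyalkylation) to give 9, where the route is rejoined.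

Further compounds
F1 | step 8 | 4β-(2-ethoxyethoxy)-5,7,3',4',5'-penta-O-benzylepigallocatechin 3-O-[3,4,5-tris(benzyloxy)benzoate] | CCOCCO[C@H]1c2c(OCc3ccccc3)cc(OCc3ccccc3)cc2O[C@H](c2cc(OCc3ccccc3)c(OCc3ccccc3)c(OCc3ccccc3)c2)[C@@H]1OC(=O)c1cc(OCc2ccccc2)c(OCc2ccccc2)c(OCc2ccccc2)c1
F2 | step 12 | 8-bromo-5,7,3',4',5'-penta-O-benzyl-(−)-epigallocatechin | Brc1c(OCc2ccccc2)cc(OCc2ccccc2)c2c1O[C@H](c1cc(OCc3ccccc3)c(OCc3ccccc3)c(OCc3ccccc3)c1)[C@H](O)C2
F3 | step 12 | 8-bromo-4β-(2-ethoxyethoxy)-5,7,3',4',5'-penta-O-benzyl-(−)-epigallocatechin | CCOCCO[C@H]1c2c(OCc3ccccc3)cc(OCc3ccccc3)c(Br)c2O[C@H](c2cc(OCc3ccccc3)c(OCc3ccccc3)c(OCc3ccccc3)c2)[C@@H]1O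
F4 | step 12 | protected tetramer 20 carrying bromine at C8 of the top unit | O=C(O[C@@H]1[C@@H](c2c(OCc3ccccc3)cc(OCc3ccccc3)c3c2O[C@H](c2ccc(OCc4ccccc4)c(OCc4ccccc4)c2)[C@H](OCc2ccccc2)C3)c2c(OCc3ccccc3)cc(OCc3ccccc3)c([C@H]3c4c(OCc5ccccc5)cc(OCc5ccccc5)c([C@H]5c6c(OCc7ccccc7)cc(OCc7ccccc7)c(Br)c6O[C@H](c6cc(OCc7ccccc7)c(OCc7ccccc7)c(OCc7ccccc7)c6)[C@@H]5O)c4O[C@H](c4cc(OCc5ccccc5)c(OCc5ccccc5)c(OCc5ccccc5)c4)[C@@H]3O)c2O[C@@H]1c1cc(OCc2ccccc2)c(OCc2ccccc2)c(OCc2ccccc2)c1)c1cc(OCc2ccccc2)c(OCc2ccccc2)c(OCc2ccccc2)c1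
F5 | step 5 | 8-formyl-3,5,7,3',4'-penta-O-benzyl-(−)-epicatechin | O=Cc1c(OCc2ccccc2)cc(OCc2ccccc2)c2c1O[C@H](c1ccc(OCc3ccccc3)c(OCc3ccccc3)c1)[C@H](OCc1ccccc1)C2
F6 | step 5 | bromomagnesium 3,5-bis(benzyloxy)phenoxide | Br[Mg]Oc1cc(OCc2ccccc2)cc(OCc2ccccc2)c1
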